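**Retrosynthetic overview**
1. Both rings close in the last step. A Ni/Cr-mediated alkenyl–aldehyde coupling forms C5–C6 and the ten-membered carbocycle, and the C6 chromium alkoxide then closes the α-methylene-γ-lactone onto the acrylate ester in the same flask.
2. The open-chain iodo-dialdehyde comes from an indium-mediated, chelation-controlled allylation (C7–C8) of an α-hydroxy aldehyde with a Z-2-(bromomethyl)enoate acetal. This sets C7 and C8 from C9, and the two isobutyrates go on before cyclisation.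
3. The α-hydroxy aldehyde half comes from aldol condensation (C1=C10) of an (S)-β-silyloxy ester (C9 from asymmetric hydrogenation) with a Z-iodoalkenyl aldehyde, then ester-to-enal adjustment.
4. The Z-iodoalkenyl aldehyde comes from propargyl alcohol, and the allyl bromide from the Morita–Baylis–Hillman adduct of dimethoxyacetaldehyde and methyl acrylate.

Assumption: positions are named by germacranolide numbering (C12 lactone carbonyl, C13 exocyclic methylene, C6 lactone CH–O, C7 ring-fusion CH, C8/C9 ester carbons, C14 formyl, C15 methyl); the given SMILES is then (6R,7S,8S,9S),1(10)E,4Z, and that enantiomer is made.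

The route is a paper design; none of it has been run. Aldehydes 23 and 27 are used without purification.

**Step 1**
Reactants: 1 prop-2-yn-1-ol
Product: 3 (2Z)-3-iodo-2-methylprop-2-en-1-ol, via alkenylmagnesium alkoxide 2 (not isolated)
Conditions: MeMgBr (2.5 equiv), CuI (10 mol%), Et2O, −10 °C → rt; then I2, −10 °C
Reagents that add atoms: methylmagnesium bromide, C[Mg]Br; iodine, II
Why: CuI-catalysed, alkoxide-directed anti-carbomagnesiation of the propargylic alcohol (Duboudin-type carbometalation) puts magnesium cis to the CH2O group, and iodinolysis of the C–Mg bond with retention fixes the Z-alkenyl iodide.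

**Step 2**
Reactants: 3 (2Z)-3-iodo-2-methylprop-2-en-1-ol
Product: 4 (1Z)-3-bromo-1-iodo-2-methylprop-1-ene
Conditions: PBr3 (0.4 equiv), Et2O, 0 °C
Reagents that add atoms: phosphorus tribromide, BrP(Br)Br
Why: SN2 bromination of the primary allylic alcohol through its phosphite ester leaves the alkene geometry and the C–I bond untouched.

**Step 3**
Reactants: 4 (1Z)-3-bromo-1-iodo-2-methylprop-1-ene; 5 N-tert-butylethanimine
Product: 8 (4Z)-5-iodo-4-methylpent-4-enal, via lithiated imine 6 (not isolated), via alkylated imine 7 (not isolated)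
Conditions: 5 (1.5 equiv), LiN(i-Pr)2, THF, −78 → 0 °C; 4, −78 °C → rt; then aq. oxalic acid, Et2O, rt
Reagents that add atoms: water, O
Why: Metalloenamine (Stork–Wittig aza-enolate) alkylation by the primary allylic bromide followed by imine hydrolysis gives the two-carbon-extended aldehyde; the aza-enolate does not exchange the alkenyl iodide.

**Step 4**
Reactants: 9 methyl 4,4-dimethoxy-3-oxobutanoate
Product: 10 methyl (3S)-3-hydroxy-4,4-dimethoxybutanoate
Conditions: H2 (50 atm), [RuCl(p-cymene)((R)-BINAP)]Cl (0.5 mol%), MeOH, 50 °C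
Reagents that add atoms: none
Why: Noyori asymmetric hydrogenation of a β-keto ester; ester–ketone chelation to the ruthenium hydride delivers hydrogen to one face, and by the usual β-keto ester model (R)-BINAP gives the carbinol that is (S) here because the acetal carbon outranks CH2CO2Me (use (S)-BINAP if the sense proves reversed for this substrate); this centre becomes C9.

**Step 5**
Reactants: 10 methyl (3S)-3-hydroxy-4,4-dimethoxybutanoate
Product: 11 methyl (3S)-4,4-dimethoxy-3-[(triethylsilyl)oxy]butanoate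
Conditions: TESCl, imidazole, CH2Cl2, 0 °C → rt
Reagents that add atoms: chlorotriethylsilane, CC[Si](CC)(CC)Cl
Why: Standard silylation of the secondary alcohol gives an ether that survives enolate chemistry and hydride reduction but falls off under the mild acid used in step 12.

**Step 6**
Reactants: 11 methyl (3S)-4,4-dimethoxy-3-[(triethylsilyl)oxy]butanoate; 8 (4Z)-5-iodo-4-methylpent-4-enal
Product: 13 methyl (6Z)-2-[(1S)-2,2-dimethoxy-1-[(triethylsilyl)oxy]ethyl]-3-hydroxy-7-iodo-6-methylhept-6-enoate (isomer mixture at C2/C3), via lithium enolate 12 (not isolated)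
Conditions: LiN(i-Pr)2, THF, −78 °C; then 8, −78 °C; aq. NH4Cl
Reagents that add atoms: none
Why: Aldol addition of the lithium ester enolate (β-silyloxy enolates do not β-eliminate at −78 °C) forms the C1–C10 bond; the two new centres are uncontrolled and are erased in step 7.

**Step 7**
Reactants: 13 aldol adduct
Product: 15 methyl (2E,6Z)-2-[(1S)-2,2-dimethoxy-1-[(triethylsilyl)oxy]ethyl]-7-iodo-6-methylhepta-2,6-dienoate, via mesylate 14 (not isolated)
Conditions: MsCl, Et3N, CH2Cl2, 0 °C; then DBU, rt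
Reagents that add atoms: none
Why: Mesylation and E1cB elimination complete the aldol condensation; only the mesylate leaves (not the silyloxy group) and the conjugated ester forms with the chain trans to CO2Me (tiglate-type E isomer, minor Z isomer removed by chromatography).

**Step 8**
Reactants: 15 dienoate
Product: 16 (2Z,6Z)-2-[(1S)-2,2-dimethoxy-1-[(triethylsilyl)oxy]ethyl]-7-iodo-6-methylhepta-2,6-dien-1-ol
Conditions: i-Bu2AlH (2.3 equiv), CH2Cl2, −78 °C; aq. potassium sodium tartrate
Reagents that add atoms: none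
Why: 1,2-Reduction of the enoate by the aluminium hydride gives the allylic alcohol; silyl ether, acetal and alkenyl iodide are inert and the geometry is unchanged (the descriptor switches to Z only by priority).

**Step 9**
Reactants: 16 allylic alcohol
Product: 17 (2E,6Z)-2-[(1S)-2,2-dimethoxy-1-[(triethylsilyl)oxy]ethyl]-7-iodo-6-methylhepta-2,6-dienal
Conditions: MnO2, CH2Cl2, rt
Reagents that add atoms: none
Why: MnO2 oxidises the allylic primary alcohol selectively to the C14 enal, which already has the thermodynamically preferred geometry (chain trans to CHO).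

**Step 10**
Reactants: 18 2,2-dimethoxyacetaldehyde; 19 methyl acrylate
Product: 20 methyl 3-hydroxy-4,4-dimethoxy-2-methylidenebutanoate (racemic)
Conditions: DABCO (20 mol%), 1,4-dioxane/H2O, rt
Reagents that add atoms: none
Why: Morita–Baylis–Hillman reaction of the acrylate with an electron-poor aldehyde; the racemic carbinol centre is erased in step 11.

**Step 11**
Reactants: 20 Morita–Baylis–Hillman adduct
Product: 22 methyl (2Z)-2-(bromomethyl)-4,4-dimethoxybut-2-enoate, via alkoxysulfonium bromide 21 (not isolated)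
Conditions: NBS, Me2S, CH2Cl2, 0 °C → rt
Reagents that add atoms: N-bromosuccinimide, BrN1C(=O)CCC1=O
Why: Corey–Kim-type activation of the allylic alcohol and SN2′ delivery of bromide give the rearranged primary allylic bromide as the favoured Z isomer (acetal carbon trans to the ester) under neutral, acetal-safe conditions.

**Step 12**
Reactants: 17 silyloxy acetal enal; 22 methyl (2Z)-2-(bromomethyl)-4,4-dimethoxybut-2-enoate
Product: 25 methyl (3R,4S,5S,6E,10Z)-3-(dimethoxymethyl)-6-formyl-4,5-dihydroxy-11-iodo-10-methyl-2-methylideneundeca-6,10-dienoate, via hydroxy aldehyde 23 (not isolated), via allylindium reagent 24 (not isolated)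
Conditions: Dowex 50WX8 (H+ form), THF/H2O, 40 °C; filter; then 22 (1.2 equiv), In powder (1.2 equiv), THF/H2O, rt
Reagents that add atoms: water, O
Why: Acid hydrolysis frees the α-hydroxy aldehyde and the aqueous indium Barbier allylation attacks it through the γ-carbon in a chair transition state; chelation of indium by the free C9–OH sets C8 syn to C9 (Cram chelate) and the Z-configured 2-(methoxycarbonyl)allylindium sets C7 syn to C8, while the hindered conjugated enal reacts more slowly.

**Step 13**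
Reactants: 25 diol
Product: 26 methyl (3R,4S,5S,6E,10Z)-3-(dimethoxymethyl)-6-formyl-11-iodo-10-methyl-2-methylidene-4,5-bis[(2-methylpropanoyl)oxy]undeca-6,10-dienoate
Conditions: (i-PrCO)2O, DMAP (cat.), pyridine, CH2Cl2, 0 °C → rt
Reagents that add atoms: 2-methylpropanoic anhydride, CC(C)C(=O)OC(=O)C(C)C
Why: DMAP-catalysed acyl transfer esterifies both secondary alcohols with the final isobutyrates straight after work-up, which also blocks lactonisation through O8; no stereocentre is touched.

**Step 14**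
Reactants: 26 diisobutyrate acetal
Product: 27 methyl (3R,4S,5S,6E,10Z)-3,6-diformyl-11-iodo-10-methyl-2-methylidene-4,5-bis[(2-methylpropanoyl)oxy]undeca-6,10-dienoate
Conditions: LiBF4, MeCN/H2O (98:2), rt
Reagents that add atoms: water, O
Why: Mild Lewis-acid hydrolysis of the dimethyl acetal frees the C6 aldehyde without touching the esters, the enal or the alkenyl iodide.

**Step 15**
Reactants: 27 iodo-dialdehyde
Product: 30 (6R,7S,8S,9S,1(10)E,4Z)-8,9-bis(isobutyryloxy)-14-oxogermacra-1(10),4,11(13)-trien-12,6-olide, via alkenylchromium species 28 (not isolated), via chromium alkoxide 29 (not isolated)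
Conditions: CrCl2 (10 equiv), NiCl2 (10 mol%), degassed DMSO/THF (3:1), 2 mM (27 added over 12 h), rt; aq. NH4Cl
Reagents that add atoms: none
Why: Intramolecular Nozaki–Hiyama–Kishi alkenylation (zerovalent nickel inserts into C–I, transmetallation gives a trivalent alkenylchromium that adds 1,2 to the C6 aldehyde with retention of the Z geometry) closes the ten-membered ring, the C14 enal being out of reach because attack there would need a trans-cycloheptene; the γ-chromium alkoxide then acylates on the acrylate methyl ester, as in chromium-mediated 2-(alkoxycarbonyl)allylations, to close the lactone, and C6 is set by Felkin–Anh addition anti to the C7–C8 bond, which gives the trans-fused lactone (6R).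

**Compound list**
1 | prop-2-yn-1-ol | C#CCO | starting material
2 | bromomagnesium (2Z)-3-(bromomagnesio)-2-methylprop-2-en-1-olate | Br[Mg]/C=C(/C)CO[Mg]Br | intermediate
3 | (2Z)-3-iodo-2-methylprop-2-en-1-ol | I/C=C(/C)CO | intermediate
4 | (1Z)-3-bromo-1-iodo-2-methylprop-1-ene | I/C=C(/C)CBr | intermediate
5 | N-tert-butylethanimine | CC=NC(C)(C)C | starting material
6 | lithium tert-butyl(ethenyl)azanide (lithiated 5) | [Li]N(C=C)C(C)(C)C | intermediate
7 | (4Z)-N-tert-butyl-5-iodo-4-methylpent-4-en-1-imine | I/C=C(/C)CCC=NC(C)(C)C | intermediate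
8 | (4Z)-5-iodo-4-methylpent-4-enal | I/C=C(/C)CCC=O | intermediate
9 | methyl 4,4-dimethoxy-3-oxobutanoate | COC(=O)CC(=O)C(OC)OC | starting material
10 | methyl (3S)-3-hydroxy-4,4-dimethoxybutanoate | COC(=O)C[C@H](O)C(OC)OC | intermediate
11 | methyl (3S)-4,4-dimethoxy-3-[(triethylsilyl)oxy]butanoate | COC(=O)C[C@H](O[Si](CC)(CC)CC)C(OC)OC | intermediate
12 | lithium enolate of 11 | COC(O[Li])=C[C@H](O[Si](CC)(CC)CC)C(OC)OC | intermediate
13 | methyl (6Z)-2-[(1S)-2,2-dimethoxy-1-[(triethylsilyl)oxy]ethyl]-3-hydroxy-7-iodo-6-methylhept-6-enoate (isomer mixture at C2/C3) | I/C=C(/C)CCC(O)C(C(=O)OC)[C@H](O[Si](CC)(CC)CC)C(OC)OC | intermediate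
14 | 3-O-methanesulfonate of 13 | I/C=C(/C)CCC(OS(C)(=O)=O)C(C(=O)OC)[C@H](O[Si](CC)(CC)CC)C(OC)OC | intermediate
15 | methyl (2E,6Z)-2-[(1S)-2,2-dimethoxy-1-[(triethylsilyl)oxy]ethyl]-7-iodo-6-methylhepta-2,6-dienoate | I/C=C(/C)CC/C=C(/C(=O)OC)[C@H](O[Si](CC)(CC)CC)C(OC)OC | intermediate
16 | (2Z,6Z)-2-[(1S)-2,2-dimethoxy-1-[(triethylsilyl)oxy]ethyl]-7-iodo-6-methylhepta-2,6-dien-1-ol | I/C=C(/C)CC/C=C(/CO)[C@H](O[Si](CC)(CC)CC)C(OC)OC | intermediate
17 | (2E,6Z)-2-[(1S)-2,2-dimethoxy-1-[(triethylsilyl)oxy]ethyl]-7-iodo-6-methylhepta-2,6-dienal | I/C=C(/C)CC/C=C(/C=O)[C@H](O[Si](CC)(CC)CC)C(OC)OC | intermediate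
18 | 2,2-dimethoxyacetaldehyde | COC(OC)C=O | starting material
19 | methyl acrylate | C=CC(=O)OC | starting material
20 | methyl 3-hydroxy-4,4-dimethoxy-2-methylidenebutanoate (racemic) | C=C(C(=O)OC)C(O)C(OC)OC | intermediate
21 | {[3-(methoxycarbonyl)-1,1-dimethoxybut-3-en-2-yl]oxy}dimethylsulfonium bromide | COC(=O)C(=C)C(O[S+](C)C)C(OC)OC.[Br-] | intermediate
22 | methyl (2Z)-2-(bromomethyl)-4,4-dimethoxybut-2-enoate | COC(=O)/C(CBr)=C/C(OC)OC | intermediate
23 | (2S,3E,7Z)-3-formyl-2-hydroxy-8-iodo-7-methylocta-3,7-dienal | I/C=C(/C)CC/C=C(/C=O)[C@H](O)C=O | intermediate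
24 | [(2Z)-2-(methoxycarbonyl)-4,4-dimethoxybut-2-en-1-yl]indium dibromide (allylindium reagent from 22, drawn as the dibromide) | COC(=O)/C(C[In](Br)Br)=C/C(OC)OC | intermediate
25 | methyl (3R,4S,5S,6E,10Z)-3-(dimethoxymethyl)-6-formyl-4,5-dihydroxy-11-iodo-10-methyl-2-methylideneundeca-6,10-dienoate | I/C=C(/C)CC/C=C(/C=O)[C@H](O)[C@@H](O)[C@@H](C(=C)C(=O)OC)C(OC)OC | intermediate
26 | methyl (3R,4S,5S,6E,10Z)-3-(dimethoxymethyl)-6-formyl-11-iodo-10-methyl-2-methylidene-4,5-bis[(2-methylpropanoyl)oxy]undeca-6,10-dienoate | I/C=C(/C)CC/C=C(/C=O)[C@H](OC(=O)C(C)C)[C@@H](OC(=O)C(C)C)[C@@H](C(=C)C(=O)OC)C(OC)OC | intermediate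
27 | methyl (3R,4S,5S,6E,10Z)-3,6-diformyl-11-iodo-10-methyl-2-methylidene-4,5-bis[(2-methylpropanoyl)oxy]undeca-6,10-dienoate | I/C=C(/C)CC/C=C(/C=O)[C@H](OC(=O)C(C)C)[C@@H](OC(=O)C(C)C)[C@@H](C(=C)C(=O)OC)C=O | intermediate
28 | alkenylchromium dichloride from 27 (C–I replaced by C–CrCl2, Z geometry kept) | Cl[Cr](Cl)/C=C(/C)CC/C=C(/C=O)[C@H](OC(=O)C(C)C)[C@@H](OC(=O)C(C)C)[C@@H](C(=C)C(=O)OC)C=O | intermediate
29 | dichlorochromium C6-alkoxide of the ten-membered hydroxy ester (C12 still the methyl ester; configuration as in 30) | Cl[Cr](Cl)O[C@@H]2/C=C(/C)CC/C=C(/C=O)[C@H](OC(=O)C(C)C)[C@@H](OC(=O)C(C)C)[C@H]2C(=C)C(=O)OC | intermediate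
30 | (3aS,4S,5S,6E,10Z,11aR)-6-formyl-10-methyl-3-methylidene-2-oxo-2,3,3a,4,5,8,9,11a-octahydrocyclodeca[b]furan-4,5-diyl bis(2-methylpropanoate) | C=C1C(=O)O[C@@H]2/C=C(/C)CC/C=C(/C=O)[C@H](OC(=O)C(C)C)[C@@H](OC(=O)C(C)C)[C@@H]12 | target

**Step count and risks**
Total step count: 15. Longest linear sequence: 11 steps (1, 2, 3, 6, 7, 8, 9, 12, 13, 14, 15).

Step 12 (hydrolysis with in situ indium allylation). The α-hydroxy aldehyde 23 may drift by α-ketol shift into conjugation, the allylindium reagent may also attack the C14 enal, and diol 25 could lactonise through O8. The fallback sets out from 16 and comes back at 25; it keeps C14 at the alcohol level during the allylation. The same resin hydrolysis of 16 gives the hydroxy aldehyde resting as the five-membered lactol (3S,4Z)-4-[(4Z)-5-iodo-4-methylpent-4-en-1-ylidene]oxolane-2,3-diol F1 (not isolated, no enal present). Indium allylation with 22 under the step 12 conditions gives methyl (3R,4S,5S,6Z,10Z)-3-(dimethoxymethyl)-4,5-dihydroxy-6-(hydroxymethyl)-11-iodo-10-methyl-2-methylideneundeca-6,10-dienoate F2. Aerobic oxidation of the primary allylic alcohol only ([Cu(MeCN)4]OTf, 2,2'-bipyridine, TEMPO, N-methylimidazole, air, MeCN, rt) then gives 25.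

Step 14 (unmasking the C6 aldehyde). Aldehyde 27 is α-branched, allylic to the acrylate and β-acyloxy, so loss of isobutyrate (E1cB) or double-bond migration can compete. The fallback sets out from 25 and comes back at 30; it postpones the isobutyrates. TBSOTf/2,6-lutidine (CH2Cl2, −78 °C) converts 25 into methyl (3R,4S,5S,6E,10Z)-4,5-bis[(tert-butyldimethylsilyl)oxy]-3-(dimethoxymethyl)-6-formyl-11-iodo-10-methyl-2-methylideneundeca-6,10-dienoate F3. LiBF4 hydrolysis as in step 14 gives methyl (3R,4S,5S,6E,10Z)-4,5-bis[(tert-butyldimethylsilyl)oxy]-3,6-diformyl-11-iodo-10-methyl-2-methylideneundeca-6,10-dienoate F4, whose β-silyloxy groups are poor leaving groups. The CrCl2/NiCl2 cyclisation–lactonisation of step 15 gives the 8,9-bis-O-(tert-butyldimethylsilyl) analogue of 30 F5. HF·pyridine (THF, 0 °C) gives the 8,9-diol lactone corresponding to 30 F6, and isobutyric anhydride/DMAP/pyridine gives 30.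

Step 15 (ring closure and lactonisation). This combination is untested: oligomerisation, decomposition of 27 under the Lewis-acidic conditions, acyl migration to the chromium alkoxide or the wrong C6 epimer (cis-fused lactone) are all possible. The fallback sets out from 26 and comes back at 30; it makes the lactone first and closes the carbocycle by olefin metathesis at C4=C5. Hydrodeiodination of 26 (Bu3SnH, Pd(PPh3)4 cat., THF, rt) gives methyl (3R,4S,5S,6E)-3-(dimethoxymethyl)-6-formyl-10-methyl-2-methylidene-4,5-bis[(2-methylpropanoyl)oxy]undeca-6,10-dienoate F7. LiBF4 hydrolysis as in step 14 gives methyl (3R,4S,5S,6E)-3,6-diformyl-10-methyl-2-methylidene-4,5-bis[(2-methylpropanoyl)oxy]undeca-6,10-dienoate F8. Intermolecular CrCl2/NiCl2 addition of vinyl bromide (1.1 equiv) to the aliphatic C6 aldehyde with in situ lactonisation gives (1S,2S,3E)-1-[(2R,3S)-2-ethenyl-4-methylidene-5-oxooxolan-3-yl]-3-formyl-7-methylocta-3,7-diene-1,2-diyl bis(2-methylpropanoate) F9 (C6 epimers separable). Ring-closing metathesis of the vinyl and isopropenyl groups (second-generation Hoveyda–Grubbs catalyst, toluene, 80 °C, 1 mM) then gives 30; the Z geometry of the new ring alkene is expected but would have to be checked.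

**Further compounds**
F1 | step 12 | (3S,4Z)-4-[(4Z)-5-iodo-4-methylpent-4-en-1-ylidene]oxolane-2,3-diol (anomer mixture) | OC1OC/C(=C/CC/C(C)=C\I)[C@@H]1O
F2 | step 12 | methyl (3R,4S,5S,6Z,10Z)-3-(dimethoxymethyl)-4,5-dihydroxy-6-(hydroxymethyl)-11-iodo-10-methyl-2-methylideneundeca-6,10-dienoate | I/C=C(/C)CC/C=C(/CO)[C@H](O)[C@@H](O)[C@@H](C(=C)C(=O)OC)C(OC)OC
F3 | step 14 | methyl (3R,4S,5S,6E,10Z)-4,5-bis[(tert-butyldimethylsilyl)oxy]-3-(dimethoxymethyl)-6-formyl-11-iodo-10-methyl-2-methylideneundeca-6,10-dienoate | I/C=C(/C)CC/C=C(/C=O)[C@H](O[Si](C)(C)C(C)(C)C)[C@@H](O[Si](C)(C)C(C)(C)C)[C@@H](C(=C)C(=O)OC)C(OC)OC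
F4 | step 14 | methyl (3R,4S,5S,6E,10Z)-4,5-bis[(tert-butyldimethylsilyl)oxy]-3,6-diformyl-11-iodo-10-methyl-2-methylideneundeca-6,10-dienoate | I/C=C(/C)CC/C=C(/C=O)[C@H](O[Si](C)(C)C(C)(C)C)[C@@H](O[Si](C)(C)C(C)(C)C)[C@@H](C(=C)C(=O)OC)C=O
F5 | step 14 | 8,9-bis-O-(tert-butyldimethylsilyl) analogue of 30 (configuration as in 30) | C=C1C(=O)O[C@@H]2/C=C(/C)CC/C=C(/C=O)[C@H](O[Si](C)(C)C(C)(C)C)[C@@H](O[Si](C)(C)C(C)(C)C)[C@@H]12
F6 | step 14 | 8,9-diol lactone corresponding to 30 (configuration as in 30) | C=C1C(=O)O[C@@H]2/C=C(/C)CC/C=C(/C=O)[C@H](O)[C@@H](O)[C@@H]12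
F7 | step 15 | methyl (3R,4S,5S,6E)-3-(dimethoxymethyl)-6-formyl-10-methyl-2-methylidene-4,5-bis[(2-methylpropanoyl)oxy]undeca-6,10-dienoate | C=C(C)CC/C=C(/C=O)[C@H](OC(=O)C(C)C)[C@@H](OC(=O)C(C)C)[C@@H](C(=C)C(=O)OC)C(OC)OC
F8 | step 15 | methyl (3R,4S,5S,6E)-3,6-diformyl-10-methyl-2-methylidene-4,5-bis[(2-methylpropanoyl)oxy]undeca-6,10-dienoate | C=C(C)CC/C=C(/C=O)[C@H](OC(=O)C(C)C)[C@@H](OC(=O)C(C)C)[C@@H](C(=C)C(=O)OC)C=O
F9 | step 15 | (1S,2S,3E)-1-[(2R,3S)-2-ethenyl-4-methylidene-5-oxooxolan-3-yl]-3-formyl-7-methylocta-3,7-diene-1,2-diyl bis(2-methylpropanoate) | C=C1C(=O)O[C@H](C=C)[C@H]1[C@H](OC(=O)C(C)C)[C@@H](OC(=O)C(C)C)/C(C=O)=C\CCC(C)=C
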